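The route rests on making the C2–C3 bond of the 1,4-dioxane ring from an open-chain diether of 4-bromocatechol. C2 is the benzylic carbon of the syringyl ring, para to its free phenol and already bound to O1; C3, bound to O4, is the α-carbon of an aryloxyacetaldehyde. Oxidising the phenol turns C2 into the electrophilic terminus of a para-quinone methide while a chiral secondary amine turns C3 into an enamine, so one operation closes the dioxane ring and sets both stereocentres as the trans pair. The precursor therefore carries a 4-hydroxy-3,5-dimethoxybenzyl group on O1 and a CH2CHO arm on O4; the resorcinol styryl unit is attached afterwards by Heck coupling at the bromide.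

Key step: step 8

Remark on locants and descriptors: the ring is numbered O1, C2 (syringyl-bearing), C3 (one-carbon arm), O4, C7 (bromine or styryl). With these locants the target is (2R,3R). The aldehyde of step 8 is (2R,3S) only because the CIP priorities at C3 change between CHO and CH2OH; the trans arrangement in space is the same.

Remark on precursor design: a free 4-hydroxybenzyl aryl ether ionises at the benzylic C–O bond under acid and expels the aryloxide under base. The aldehyde is therefore carried as an allyl ether (unmasked oxidatively at neutral pH) and the syringyl phenol as a TBS ether (removed last with buffered fluoride). The benzylic ether is made by Mitsunobu coupling so that no silyl transfer between phenols can occur.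

Remark on the catalyst: (R)-2-[diphenyl(trimethylsilyloxy)methyl]pyrrolidine, C[Si](C)(C)OC(c1ccccc1)(c1ccccc1)[C@H]1CCCN1, is chosen from the usual steric-shielding model of diarylprolinol silyl ethers. If the tethered closure shows the opposite sense, the (S)-amine is used instead.

Step 1
Reactants: 1 5-bromosalicylaldehyde (5-bromo-2-hydroxybenzaldehyde); 2 allyl bromide
Product: 3 2-(allyloxy)-5-bromobenzaldehyde
Conditions: K2CO3, DMF, rt
Reagents that add atoms: none
Why: Williamson etherification of the acidic salicylaldehyde phenol with an allylic bromide is reliable and puts the masked two-carbon aldehyde arm on the oxygen para to bromine, the future O4.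

Step 2
Reactants: 3 2-(allyloxy)-5-bromobenzaldehyde
Product: 5 2-(allyloxy)-5-bromophenol, via aryl formate 4 (not isolated)
Conditions: 30% H2O2, H2SO4 (cat.), MeOH, rt
Reagents that add atoms: hydrogen peroxide, OO
Why: Acid-catalysed Dakin oxidation (Baeyer–Villiger type): the electron-rich ortho-alkoxyaryl group migrates in the peroxide adduct and formate 4 is methanolysed in the same pot, while the terminal alkene and the aryl bromide are inert to H2O2.

Step 3
Reactants: 6 syringaldehyde (4-hydroxy-3,5-dimethoxybenzaldehyde)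
Product: 7 4-(tert-butyldimethylsilyloxy)-3,5-dimethoxybenzaldehyde
Conditions: TBSCl, imidazole, DMF, rt
Reagents that add atoms: tert-butyldimethylsilyl chloride, CC(C)(C)[Si](C)(C)Cl
Why: Silylation of the phenol gives an ether that is stable to base and oxidants and that fluoride can later remove under near-neutral conditions.

Step 4
Reactants: 7 4-(tert-butyldimethylsilyloxy)-3,5-dimethoxybenzaldehyde
Product: 8 [4-(tert-butyldimethylsilyloxy)-3,5-dimethoxyphenyl]methanol
Conditions: NaBH4, THF/MeOH, 0 °C
Reagents that add atoms: none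
Why: Borohydride reduction of an aromatic aldehyde to the benzylic alcohol is chemoselective and should leave the hindered aryl silyl ether intact at 0 °C.

Step 5
Reactants: 5 2-(allyloxy)-5-bromophenol; 8 [4-(tert-butyldimethylsilyloxy)-3,5-dimethoxyphenyl]methanol
Product: 9 1-(allyloxy)-4-bromo-2-{[4-(tert-butyldimethylsilyloxy)-3,5-dimethoxybenzyl]oxy}benzene
Conditions: PPh3, DIAD, THF, 0 °C → rt
Reagents that add atoms: none
Why: Mitsunobu etherification of a phenol with a primary, electron-rich benzylic alcohol forms the O1–benzyl bond under neutral conditions and avoids the silyl transfer between phenols that a carbonate-mediated alkylation could cause.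

Step 6
Reactants: 9 1-(allyloxy)-4-bromo-2-{[4-(tert-butyldimethylsilyloxy)-3,5-dimethoxybenzyl]oxy}benzene
Product: 11 2-(4-bromo-2-{[4-(tert-butyldimethylsilyloxy)-3,5-dimethoxybenzyl]oxy}phenoxy)acetaldehyde, via vicinal diol 10 (not isolated)
Conditions: OsO4 (2 mol%), NaIO4 (4 equiv), 2,6-lutidine, dioxane/H2O 3:1, rt
Reagents that add atoms: osmium tetroxide, O=[Os](=O)(=O)=O; sodium periodate, [Na+].[O-]I(=O)(=O)=O
Why: Lemieux–Johnson cleavage (catalytic dihydroxylation, then periodate glycol cleavage) unmasks the aldehyde at neutral pH, so neither the benzylic aryl ether nor the silyl ether is touched, and the lutidine buffer suppresses over-oxidation.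

Step 7
Reactants: 11 2-(4-bromo-2-{[4-(tert-butyldimethylsilyloxy)-3,5-dimethoxybenzyl]oxy}phenoxy)acetaldehyde
Product: 12 2-[4-bromo-2-(4-hydroxy-3,5-dimethoxybenzyloxy)phenoxy]acetaldehyde
Conditions: TBAF (1.1 equiv), AcOH (1.1 equiv), THF, 0 °C, short contact; used at once
Reagents that add atoms: none
Why: Fluoride cleavage of an aryl silyl ether is fast at 0 °C, and the acetic acid buffer keeps the liberated phenol protonated so that it neither expels the benzylic aryloxide nor promotes aldol reaction of the aldehyde.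

Step 8
Reactants: 12 2-[4-bromo-2-(4-hydroxy-3,5-dimethoxybenzyloxy)phenoxy]acetaldehyde
Product: 15 (2R,3S)-7-bromo-2-(4-hydroxy-3,5-dimethoxyphenyl)-2,3-dihydro-1,4-benzodioxine-3-carbaldehyde (trans), via quinone methide 13 (not isolated), via quinone methide enamine 14 (not isolated)
Conditions: DDQ (1.0 equiv), 4 Å MS, CH2Cl2, −40 °C; then (R)-2-[diphenyl(trimethylsilyloxy)methyl]pyrrolidine (20 mol%), −40 → 0 °C
Reagents that add atoms: none
Why: Proposed new method: DDQ removes two electrons and two protons from the syringyl phenol of 12 to give quinone methide 13, whose exocyclic carbon (future C2) already bears O1; the amine, added only after the oxidant is spent, condenses with the aldehyde to the (E)-enamine 14, whose nucleophilic carbon (future C3) adds to the methide carbon, and rearomatisation followed by hydrolysis should release 15 and the catalyst. The closest known reaction types are the amine-catalysed enantioselective 1,6-addition of aldehydes to para-quinone methides and the DDQ-mediated dehydrogenative coupling of benzylic C–H bonds with enamine-activated aldehydes, neither of which has been run as a ring closure onto an oxygen-substituted methide. The dioxane ring closes in a 6-exo-trig mode, the enamine and the methide double bonds both lying outside the forming ring. C3 is controlled by the catalyst: the diphenyl(silyloxy)methyl group of the (R)-amine blocks one face of the s-trans enamine so that the methide is expected to add to the Si face of the enamine carbon, which corresponds to 3S in 15. C2 is controlled by the substrate: a chair-like transition state with the quinonoid ring and the iminium arm both equatorial leads to the trans ring, and reversible opening of the C2–O1 bond through the quinone methide should let any cis isomer drain to trans. The step needs oxidation at the syringyl ring only and carbon rather than nitrogen or oxygen capture of the methide: the 2,6-dimethoxyphenol is by far the most easily oxidised site, the aldehyde has no β-hydrogen and cannot be dehydrogenated to an enal, and the tether should make six-membered carbon attack faster than intermolecular capture by the hindered amine.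

Step 9
Reactants: 15 (2R,3S)-7-bromo-2-(4-hydroxy-3,5-dimethoxyphenyl)-2,3-dihydro-1,4-benzodioxine-3-carbaldehyde
Product: 16 [(2R,3R)-7-bromo-2-(4-hydroxy-3,5-dimethoxyphenyl)-2,3-dihydro-1,4-benzodioxin-3-yl]methanol (trans)
Conditions: NaBH4, CH2Cl2/MeOH, −20 °C, on crude 15
Reagents that add atoms: none
Why: Borohydride reduction of the crude aldehyde at low temperature removes the epimerisable, β-elimination-prone formyl group at once, leaving C3 configurationally stable without touching C2 or the aryl bromide.

Step 10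
Reactants: 16 [(2R,3R)-7-bromo-2-(4-hydroxy-3,5-dimethoxyphenyl)-2,3-dihydro-1,4-benzodioxin-3-yl]methanol
Product: 17 (2R,3R)-7-bromo-3-[(tert-butyldimethylsilyloxy)methyl]-2-[4-(tert-butyldimethylsilyloxy)-3,5-dimethoxyphenyl]-2,3-dihydro-1,4-benzodioxine
Conditions: TBSCl (2.5 equiv), imidazole, DMF, rt
Reagents that add atoms: tert-butyldimethylsilyl chloride, CC(C)(C)[Si](C)(C)Cl
Why: Silylation of the phenol and the primary alcohol blocks the phenoxide-triggered opening of the C2–O1 bond, which could epimerise C2 under the basic, warm conditions of the coupling.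

Step 11
Reactants: 18 3,5-dihydroxybenzaldehyde
Product: 19 3,5-bis(tert-butyldimethylsilyloxy)benzaldehyde
Conditions: TBSCl (2.4 equiv), imidazole, DMF, rt
Reagents that add atoms: tert-butyldimethylsilyl chloride, CC(C)(C)[Si](C)(C)Cl
Why: Standard bis-silylation of the resorcinol hydroxyls makes the aldehyde compatible with the ylide of the next step and gives a non-polar coupling partner.

Step 12
Reactants: 19 3,5-bis(tert-butyldimethylsilyloxy)benzaldehyde
Product: 20 3,5-bis(tert-butyldimethylsilyloxy)styrene
Conditions: Ph3PCH3Br, n-BuLi, THF, 0 °C → rt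
Reagents that add atoms: methyltriphenylphosphonium bromide, C[P+](c1ccccc1)(c1ccccc1)c1ccccc1.[Br-]
Why: Wittig methylenation with the non-stabilised ylide converts the aromatic aldehyde into the terminal styrene without affecting the aryl silyl ethers.

Step 13
Reactants: 17 (2R,3R)-7-bromo-3-[(tert-butyldimethylsilyloxy)methyl]-2-[4-(tert-butyldimethylsilyloxy)-3,5-dimethoxyphenyl]-2,3-dihydro-1,4-benzodioxine; 20 3,5-bis(tert-butyldimethylsilyloxy)styrene
Product: 21 (2R,3R)-7-[(E)-3,5-bis(tert-butyldimethylsilyloxy)styryl]-3-[(tert-butyldimethylsilyloxy)methyl]-2-[4-(tert-butyldimethylsilyloxy)-3,5-dimethoxyphenyl]-2,3-dihydro-1,4-benzodioxine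
Conditions: Pd2(dba)3 (2.5 mol%), [HP(t-Bu)3]BF4 (10 mol%), Cy2NMe, dioxane, 80 °C
Reagents that add atoms: none
Why: Mizoroki–Heck coupling: the bulky electron-rich phosphine enables oxidative addition into the electron-rich aryl bromide at moderate temperature, and syn insertion at the terminal carbon followed by syn β-hydride elimination should give the (E)-stilbene while the two stereocentres, now flanked only by ethers, are untouched.

Step 14
Reactants: 21 (2R,3R)-7-[(E)-3,5-bis(tert-butyldimethylsilyloxy)styryl]-3-[(tert-butyldimethylsilyloxy)methyl]-2-[4-(tert-butyldimethylsilyloxy)-3,5-dimethoxyphenyl]-2,3-dihydro-1,4-benzodioxine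
Product: 22 (2R,3R)-7-[(E)-3,5-dihydroxystyryl]-2-(4-hydroxy-3,5-dimethoxyphenyl)-3-(hydroxymethyl)-2,3-dihydro-1,4-benzodioxine
Conditions: TBAF (6 equiv), AcOH (6 equiv), THF, 0 °C → rt
Reagents that add atoms: none
Why: Global fluoride desilylation of three aryl and one primary alkyl silyl ether; the acetic acid buffer prevents phenoxide formation and thus epimerisation at C2, and neither the (E)-alkene nor the stereocentres should be affected.

Compound list

1 | 5-bromosalicylaldehyde | O=Cc1cc(Br)ccc1O | starting material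
2 | allyl bromide | C=CCBr | starting material
3 | 2-(allyloxy)-5-bromobenzaldehyde | O=Cc1cc(Br)ccc1OCC=C | intermediate
4 | 2-(allyloxy)-5-bromophenyl formate | O=COc1cc(Br)ccc1OCC=C | intermediate
5 | 2-(allyloxy)-5-bromophenol | Oc1cc(Br)ccc1OCC=C | intermediate
6 | syringaldehyde | COc1cc(C=O)cc(OC)c1O | starting material
7 | 4-(tert-butyldimethylsilyloxy)-3,5-dimethoxybenzaldehyde | COc1cc(C=O)cc(OC)c1O[Si](C)(C)C(C)(C)C | intermediate
8 | [4-(tert-butyldimethylsilyloxy)-3,5-dimethoxyphenyl]methanol | COc1cc(CO)cc(OC)c1O[Si](C)(C)C(C)(C)C | intermediate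
9 | 1-(allyloxy)-4-bromo-2-{[4-(tert-butyldimethylsilyloxy)-3,5-dimethoxybenzyl]oxy}benzene | COc1cc(COc2cc(Br)ccc2OCC=C)cc(OC)c1O[Si](C)(C)C(C)(C)C | intermediate
10 | 3-(4-bromo-2-{[4-(tert-butyldimethylsilyloxy)-3,5-dimethoxybenzyl]oxy}phenoxy)propane-1,2-diol (racemic) | COc1cc(COc2cc(Br)ccc2OCC(O)CO)cc(OC)c1O[Si](C)(C)C(C)(C)C | intermediate
11 | 2-(4-bromo-2-{[4-(tert-butyldimethylsilyloxy)-3,5-dimethoxybenzyl]oxy}phenoxy)acetaldehyde | COc1cc(COc2cc(Br)ccc2OCC=O)cc(OC)c1O[Si](C)(C)C(C)(C)C | intermediate
12 | 2-[4-bromo-2-(4-hydroxy-3,5-dimethoxybenzyloxy)phenoxy]acetaldehyde | COc1cc(COc2cc(Br)ccc2OCC=O)cc(OC)c1O | intermediate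
13 | 2-(4-bromo-2-{[(3,5-dimethoxy-4-oxocyclohexa-2,5-dien-1-ylidene)methyl]oxy}phenoxy)acetaldehyde (aryloxy para-quinone methide) | COC1=CC(=COc2cc(Br)ccc2OCC=O)C=C(OC)C1=O | intermediate
14 | (E)-enamine of 13 with (R)-2-[diphenyl(trimethylsilyloxy)methyl]pyrrolidine | COC1=CC(=COc2cc(Br)ccc2O/C=C/N3CCC[C@@H]3C(c4ccccc4)(c5ccccc5)O[Si](C)(C)C)C=C(OC)C1=O | intermediate
15 | (2R,3S)-7-bromo-2-(4-hydroxy-3,5-dimethoxyphenyl)-2,3-dihydro-1,4-benzodioxine-3-carbaldehyde (trans) | COc1cc([C@H]2Oc3cc(Br)ccc3O[C@@H]2C=O)cc(OC)c1O | intermediate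
16 | [(2R,3R)-7-bromo-2-(4-hydroxy-3,5-dimethoxyphenyl)-2,3-dihydro-1,4-benzodioxin-3-yl]methanol (trans) | COc1cc([C@H]2Oc3cc(Br)ccc3O[C@@H]2CO)cc(OC)c1O | intermediate
17 | (2R,3R)-7-bromo-3-[(tert-butyldimethylsilyloxy)methyl]-2-[4-(tert-butyldimethylsilyloxy)-3,5-dimethoxyphenyl]-2,3-dihydro-1,4-benzodioxine | COc1cc([C@H]2Oc3cc(Br)ccc3O[C@@H]2CO[Si](C)(C)C(C)(C)C)cc(OC)c1O[Si](C)(C)C(C)(C)C | intermediate
18 | 3,5-dihydroxybenzaldehyde | O=Cc1cc(O)cc(O)c1 | starting material
19 | 3,5-bis(tert-butyldimethylsilyloxy)benzaldehyde | O=Cc1cc(O[Si](C)(C)C(C)(C)C)cc(O[Si](C)(C)C(C)(C)C)c1 | intermediate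
20 | 3,5-bis(tert-butyldimethylsilyloxy)styrene | C=Cc1cc(O[Si](C)(C)C(C)(C)C)cc(O[Si](C)(C)C(C)(C)C)c1 | intermediate
21 | (2R,3R)-7-[(E)-3,5-bis(tert-butyldimethylsilyloxy)styryl]-3-[(tert-butyldimethylsilyloxy)methyl]-2-[4-(tert-butyldimethylsilyloxy)-3,5-dimethoxyphenyl]-2,3-dihydro-1,4-benzodioxine | COc1cc([C@H]2Oc3cc(/C=C/c4cc(O[Si](C)(C)C(C)(C)C)cc(O[Si](C)(C)C(C)(C)C)c4)ccc3O[C@@H]2CO[Si](C)(C)C(C)(C)C)cc(OC)c1O[Si](C)(C)C(C)(C)C | intermediate
22 | (2R,3R)-7-[(E)-3,5-dihydroxystyryl]-2-(4-hydroxy-3,5-dimethoxyphenyl)-3-(hydroxymethyl)-2,3-dihydro-1,4-benzodioxine | COc1cc([C@H]2Oc3cc(/C=C/c4cc(O)cc(O)c4)ccc3O[C@@H]2CO)cc(OC)c1O | target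

Total step count: 14. Longest linear sequence: 10 steps (steps 1, 2, 5, 6, 7, 8, 9, 10, 13, 14, from 5-bromosalicylaldehyde).

Steps most likely to fail

Step 8 (proposed new method). Several processes could defeat it:
- collapse of the aryloxy quinone methide to syringaldehyde and the bromophenol, through traces of water or through addition of the amine followed by loss of the aryloxide;
- ionisation of the benzylic C–O bond of the precursor before oxidation;
- weak facial control in the tethered addition;
- β-elimination of O1 from the product through its own enamine.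

The fallback uses known chemistry only, sets out from 7 and 5 and rejoins the route at 17. Horner–Wadsworth–Emmons olefination of 7 with triethyl phosphonoacetate (NaH, THF) would give ethyl (E)-3-[4-(tert-butyldimethylsilyloxy)-3,5-dimethoxyphenyl]prop-2-enoate F1. Reduction with i-Bu2AlH (CH2Cl2, −78 °C) gives (E)-3-[4-(tert-butyldimethylsilyloxy)-3,5-dimethoxyphenyl]prop-2-en-1-ol F2. Sharpless asymmetric epoxidation (Ti(OiPr)4, L-(+)-diethyl tartrate, t-BuOOH, 4 Å MS, CH2Cl2, −20 °C) gives {(2S,3S)-3-[4-(tert-butyldimethylsilyloxy)-3,5-dimethoxyphenyl]oxiran-2-yl}methanol F3. Phenol 5 then opens the epoxide at the benzylic carbon with inversion (Ti(OiPr)4-assisted C3-selective opening, CH2Cl2, rt) to give (2S,3R)-3-(2-allyloxy-5-bromophenoxy)-3-[4-(tert-butyldimethylsilyloxy)-3,5-dimethoxyphenyl]propane-1,2-diol F4, which fixes the O1–C2 bond. Selective silylation of the primary hydroxyl (TBSCl, imidazole, CH2Cl2, 0 °C) gives the secondary alcohol (2S,3R)-3-(2-allyloxy-5-bromophenoxy)-1-(tert-butyldimethylsilyloxy)-3-[4-(tert-butyldimethylsilyloxy)-3,5-dimethoxyphenyl]propan-2-ol F5. Removal of the allyl group (Pd(PPh3)4 cat., morpholine, THF, rt) gives the phenol 4-bromo-2-{(1R,2S)-3-(tert-butyldimethylsilyloxy)-1-[4-(tert-butyldimethylsilyloxy)-3,5-dimethoxyphenyl]-2-hydroxypropoxy}phenol F6. Intramolecular Mitsunobu etherification (PPh3, DIAD, THF) closes the O4–C3 bond with inversion and delivers 17, with both stereocentres traced to the epoxidation.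

Step 7. Once the phenol is free, fluoride or acetate could trigger loss of the aryloxide from the para-hydroxybenzyl ether (1,6-elimination) or aldol self-condensation of the aldehyde. The fallback sets out from 1 and 8 and rejoins at 12; it frees the phenol while the carbonyl is still an unreactive amide. Alkylation of 1 with 2-chloro-N-methoxy-N-methylacetamide (K2CO3, KI cat., DMF) would give 2-(4-bromo-2-formylphenoxy)-N-methoxy-N-methylacetamide F7. Dakin oxidation (H2O2, H2SO4 cat., MeOH) gives 2-(4-bromo-2-hydroxyphenoxy)-N-methoxy-N-methylacetamide F8. Mitsunobu coupling with 8 (PPh3, DIAD, THF) gives 2-(4-bromo-2-{[4-(tert-butyldimethylsilyloxy)-3,5-dimethoxybenzyl]oxy}phenoxy)-N-methoxy-N-methylacetamide F9. Desilylation (TBAF, THF, 0 °C) gives 2-[4-bromo-2-(4-hydroxy-3,5-dimethoxybenzyloxy)phenoxy]-N-methoxy-N-methylacetamide F10. Weinreb reduction (i-Bu2AlH, 2.2 equiv, THF, −78 °C; Rochelle salt work-up) then releases 12 only on neutral work-up of the chelated tetrahedral intermediate.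

Step 13. Oxidative addition into the electron-rich aryl bromide could be slow, leading to stalled conversion, partial loss of aryl silyl groups on prolonged heating, or some 1,1-diarylethylene from insertion with the wrong regiochemistry. The fallback sets out from 20 and 17 and rejoins at 21. Cross-metathesis of 20 with vinylboronic acid pinacol ester (second-generation Grubbs catalyst, CH2Cl2, 40 °C) would give (E)-2-[3,5-bis(tert-butyldimethylsilyloxy)styryl]-4,4,5,5-tetramethyl-1,3,2-dioxaborolane F11. Suzuki–Miyaura coupling of this boronate with 17 (Pd(dppf)Cl2, K3PO4, dioxane/H2O, 70 °C) gives 21 with the alkene geometry fixed by the boronate.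

Further compounds

F1 | step 8 | ethyl (E)-3-[4-(tert-butyldimethylsilyloxy)-3,5-dimethoxyphenyl]prop-2-enoate | CCOC(=O)/C=C/c1cc(OC)c(O[Si](C)(C)C(C)(C)C)c(OC)c1
F2 | step 8 | (E)-3-[4-(tert-butyldimethylsilyloxy)-3,5-dimethoxyphenyl]prop-2-en-1-ol | OC/C=C/c1cc(OC)c(O[Si](C)(C)C(C)(C)C)c(OC)c1
F3 | step 8 | {(2S,3S)-3-[4-(tert-butyldimethylsilyloxy)-3,5-dimethoxyphenyl]oxiran-2-yl}methanol | OC[C@@H]1O[C@H]1c1cc(OC)c(O[Si](C)(C)C(C)(C)C)c(OC)c1
F4 | step 8 | (2S,3R)-3-(2-allyloxy-5-bromophenoxy)-3-[4-(tert-butyldimethylsilyloxy)-3,5-dimethoxyphenyl]propane-1,2-diol | OC[C@H](O)[C@H](Oc1cc(Br)ccc1OCC=C)c1cc(OC)c(O[Si](C)(C)C(C)(C)C)c(OC)c1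
F5 | step 8 | (2S,3R)-3-(2-allyloxy-5-bromophenoxy)-1-(tert-butyldimethylsilyloxy)-3-[4-(tert-butyldimethylsilyloxy)-3,5-dimethoxyphenyl]propan-2-ol | CC(C)(C)[Si](C)(C)OC[C@H](O)[C@H](Oc1cc(Br)ccc1OCC=C)c1cc(OC)c(O[Si](C)(C)C(C)(C)C)c(OC)c1
F6 | step 8 | 4-bromo-2-{(1R,2S)-3-(tert-butyldimethylsilyloxy)-1-[4-(tert-butyldimethylsilyloxy)-3,5-dimethoxyphenyl]-2-hydroxypropoxy}phenol | CC(C)(C)[Si](C)(C)OC[C@H](O)[C@H](Oc1cc(Br)ccc1O)c1cc(OC)c(O[Si](C)(C)C(C)(C)C)c(OC)c1
F7 | step 7 | 2-(4-bromo-2-formylphenoxy)-N-methoxy-N-methylacetamide | CON(C)C(=O)COc1ccc(Br)cc1C=O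
F8 | step 7 | 2-(4-bromo-2-hydroxyphenoxy)-N-methoxy-N-methylacetamide | CON(C)C(=O)COc1ccc(Br)cc1O
F9 | step 7 | 2-(4-bromo-2-{[4-(tert-butyldimethylsilyloxy)-3,5-dimethoxybenzyl]oxy}phenoxy)-N-methoxy-N-methylacetamide | CON(C)C(=O)COc1ccc(Br)cc1OCc1cc(OC)c(O[Si](C)(C)C(C)(C)C)c(OC)c1
F10 | step 7 | 2-[4-bromo-2-(4-hydroxy-3,5-dimethoxybenzyloxy)phenoxy]-N-methoxy-N-methylacetamide | CON(C)C(=O)COc1ccc(Br)cc1OCc1cc(OC)c(O)c(OC)c1
F11 | step 13 | (E)-2-[3,5-bis(tert-butyldimethylsilyloxy)styryl]-4,4,5,5-tetramethyl-1,3,2-dioxaborolane | CC1(C)OB(/C=C/c2cc(O[Si](C)(C)C(C)(C)C)cc(O[Si](C)(C)C(C)(C)C)c2)OC1(C)C
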